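**Retrosynthetic overview**
1. Feature: ring A (C1–C2–C3–C4–C5–C10) with its C1–O–C4 bridge is a 7-oxabicyclo[2.2.1]heptane, which is a hydrogenated furan–alkene adduct. C1–C4 and the oxygen come from a 2-substituted furan whose side-chain carbon is C15. C5–C10 comes from an (E)-alkene, as shown by C6 exo on C5 against C9 endo and C14 exo on C10.
2. Lactone (last ring): the C8–O bond forms when the C12 acid opens an 8α,9α-epoxide, which sets C8 and C9. The acrylic acid is grown from a C7 vinyl group by hydroboration, oxidation and methylenation with HCHO (C13).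
3. Ring B: C8=C9 by ring-closing metathesis of a triene. C6–C7 comes from pentadienylation of the C6 aldehyde, the C9 ester becomes the third vinyl group, and the angelate goes on after closure.
4. Ring A: C4–C5 and C1–C10 by intramolecular furan Diels–Alder reaction of an S-furfuryl mesaconate thioester. Raney Ni then removes sulfur (C15–S to CH3, C6 to CH2OH). A menthyl ester at C9 makes the two facial adducts separable diastereomers.
5. Ring order: ring A with its oxygen bridge (plus a temporary thiolactone), then ring B, then the γ-lactone.

Key step: step 5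

Descriptors: eudesmane numbering is used, and α/β refer to the usual drawing with C14 β. The SMILES reads as 1β,4β-epoxy, 5α-H, 6α-OAng, 7α-H, 8β-O (lactone), 9α-OH.
Assumption: the menthyl ester is not required to induce facial selectivity. It is assumed only that the two facial diastereomers can be separated at hydroxy ester 12 and assigned there by X-ray analysis.

**Step 1**
Reactants: 1 (−)-menthol; 2 2-bromopropanoyl bromide
Product: 3 (1R,2S,5R)-menthyl 2-bromopropanoate (both epimers at the C–Br carbon)
Conditions: pyridine, CH2Cl2, 0 °C to rt
Reagents that add atoms: none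
Why: Esterification of a secondary alcohol with an acid bromide leaves the menthyl stereocentres untouched, and the C–Br centre forms as a mixture that disappears in step 2.

**Step 2**
Reactants: 3 menthyl 2-bromopropanoate
Product: 5 (1R,2S,5R)-menthyl 2-(triphenylphosphoranylidene)propanoate, via phosphonium bromide 4 (not isolated)
Conditions: PPh3, toluene, 90 °C; then 1 M NaOH, CH2Cl2, 0 °C
Reagents that add atoms: triphenylphosphine, c1ccc(cc1)P(c1ccccc1)c1ccccc1
Why: SN2 quaternisation of PPh3 by the α-bromo ester and deprotonation of the acidic α-C–H give the ester-stabilised ylide (Wittig reagent preparation), in which the former C–Br centre is planar.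

**Step 3**
Reactants: 5 menthyl ylide; 6 glyoxylic acid monohydrate
Product: 7 (E)-4-[(1R,2S,5R)-menthyloxy]-3-methyl-4-oxobut-2-enoic acid (mesaconic acid 1-menthyl ester)
Conditions: CH2Cl2, 0 °C to rt
Reagents that add atoms: none
Why: Wittig olefination of the aldehyde carbon of glyoxylic acid with an α-methyl ester-stabilised ylide should be (E)-selective (carbonyl groups trans), and it fixes without ambiguity that the free acid (C6) sits on the CH end (C5) and the menthyl ester (C9) on the methyl-bearing end (C10).

**Step 4**
Reactants: 7 mesaconic acid 1-menthyl ester; 8 furan-2-ylmethanethiol (furfuryl mercaptan)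
Product: 10 1-menthyl 4-[S-(furan-2-ylmethyl)] (E)-2-methylbut-2-enedioate 4-thioate, via acid chloride 9 (not isolated)
Conditions: (COCl)2, cat. DMF, CH2Cl2, 0 °C to rt, evaporate; then 8, pyridine, CH2Cl2, −30 °C
Reagents that add atoms: none
Why: In this thioesterification through the acid chloride, S-acylation at low temperature with a weak base should outrun conjugate addition of the thiol to the sluggish trisubstituted acceptor, and the (E)-geometry rules out return to a cyclic anhydride.

**Step 5**
Reactants: 10 S-furfuryl menthyl mesaconate thioester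
Product: 11 thiolactone-fused 7-oxabicyclo[2.2.1]hept-2-ene (C2=C3; thiolactone C4–C15–S–C6–C5 on the exo face; C9 menthyl ester endo and C14 exo on C10), formed together with its facial diastereomer
Conditions: 5 M LiClO4 in Et2O, 0.02 M, 23 °C, dark; aqueous work-up below 10 °C, used crude at once
Reagents that add atoms: none
Why: Proposed new method: a concerted, suprafacial, normal-demand [4+2] cycloaddition in which the furan (C1–C4) adds across the C5=C10 alkene, whose LUMO is lowered by the thioester and by lithium coordination to the C9 ester; the closest known reactions are the intramolecular furan Diels–Alder closures of 2-furfuryl fumarate esters and N-furfuryl fumaramides and the LiClO4- or pressure-assisted additions of furan to sulfur-bridged maleic anhydrides, but neither a thioester tether nor a trisubstituted mesaconate has been tried. The carbocycle C1–C2–C3–C4–C5–C10 closes by the cycloaddition itself (bonds C4–C5 and C1–C10), and the five-membered thiolactone C4–C15–S–C6–C5 closes in the same event in the fused mode, because its three-atom tether ends on C4 and C5. C1 and C4 are tied to each other by the oxygen bridge, C5 is fixed by the tether, which is too short to span the endo face and so puts C6 exo, and C10 is fixed by the (E)-alkene, which then places the C9 ester endo and C14 exo. Regiochemistry needs nothing beyond the tether, and facial selectivity is not relied on, since the menthyl ester turns the two faces into diastereomers that are parted after step 6. The long C–S bonds, the small C–S–C angle and the low rotation barrier of a thioester should ease the fold that ordinary esters resist, and the ketone-like thioester carbonyl activates the alkene more than an ester does. Cycloreversion is the real threat, so the reaction is run at room temperature in a medium that favours the compact adduct, and the crude product is hydrogenated immediately.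

**Step 6**
Reactants: 11 thiolactone adduct
Product: 12 hydroxy ester (7-oxabicyclo[2.2.1]heptane with C15 methyl on C4; exo CH2OH = C6 on C5; endo menthyl ester = C9 and exo methyl = C14 on C10)
Conditions: Raney Ni (W-2, large excess), H2 (1 atm), EtOH, 0 °C to 50 °C; then chromatography and crystallisation to remove the facial diastereomer
Reagents that add atoms: none
Why: Hydrogenation of the strained C2=C3 alkene comes first and ends cycloreversion, after which Raney-nickel desulfurisation cleaves C15–S to the methyl group and the acyl–S bond through the aldehyde to the C6 alcohol (thioester-to-alcohol reduction), with no stereocentre touched and with the trans C6 and C9 arms unable to lactonise.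

**Step 7**
Reactants: 12 hydroxy ester
Product: 13 exo C6 aldehyde with endo C9 menthyl ester
Conditions: Dess–Martin periodinane, NaHCO3, CH2Cl2, 0 °C to rt
Reagents that add atoms: none
Why: Dess–Martin oxidation under buffered, non-basic conditions should leave the C5–H next to the new aldehyde unepimerised, and the exo aldehyde is in any case the more stable epimer.

**Step 8**
Reactants: 14 penta-1,4-dien-3-ol
Product: 15 (E)-5-bromopenta-1,3-diene
Conditions: 48% aq HBr, 0 °C; used fresh
Reagents that add atoms: hydrogen bromide, Br
Why: Allylic substitution with transposition through the pentadienyl cation gives the conjugated primary (E)-bromide as the preferred isomer.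

**Step 9**
Reactants: 13 C6 aldehyde; 15 (E)-5-bromopenta-1,3-diene
Product: 17 6α-alcohol (6S) carrying a penta-1,4-dien-3-yl group (C7 with two vinyl groups), via pentadienylindium dibromide 16 (not isolated)
Conditions: In powder, DMF, 0 °C to rt; then aq NH4Cl
Reagents that add atoms: none
Why: Barbier-type indium pentadienylation is known to react at the central (γ) carbon to give the 3-substituted penta-1,4-diene; C6 is set by attack on the aldehyde rotamer whose formyl H lies in the cleft between C14 and C15 and whose oxygen can be held by trivalent indium together with the bridge oxygen (1,3-chelate), the open face of which leads to the 6α-alcohol, while C7 is not yet stereogenic.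

**Step 10**
Reactants: 17 hydroxy menthyl ester
Product: 18 diol (6α-OH and C9 CH2OH)
Conditions: LiAlH4, THF, reflux; Fieser work-up
Reagents that add atoms: none
Why: Ester reduction with LiAlH4, helped by the neighbouring aluminium alkoxide at C6, releases the auxiliary and gives the neopentyl C9 alcohol without touching the isolated alkenes or any stereocentre.

**Step 11**
Reactants: 18 diol
Product: 19 hydroxy aldehyde (6α-OH and C9 CHO)
Conditions: TEMPO (20 mol %), PhI(OAc)2, CH2Cl2, rt
Reagents that add atoms: none
Why: Oxoammonium (TEMPO) oxidation is selective for primary over secondary alcohols, here reinforced by the shielding of the C6 carbinol, and the trans arms cannot form a five-membered lactol that would be over-oxidised.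

**Step 12**
Reactants: 19 hydroxy aldehyde
Product: 20 triene alcohol (vinyl on C10; two vinyl groups on C7)
Conditions: MePPh3Br, KOtBu, THF, 0 °C to 40 °C
Reagents that add atoms: methyltriphenylphosphonium bromide, C[P+](c1ccccc1)(c1ccccc1)c1ccccc1.[Br-]
Why: Wittig methylenation of a non-enolisable neopentyl aldehyde, with extra ylide to cover the free hydroxyl.

**Step 13**
Reactants: 20 triene alcohol
Product: 21 ring B cyclohexene (C8=C9) with 6α-OH and 7β-vinyl
Conditions: second-generation Grubbs catalyst (10 mol %), 1,4-benzoquinone (20 mol %), toluene (2 mM), 80 °C, argon sparge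
Reagents that add atoms: none
Why: In this ring-closing metathesis with selection between two diastereotopic vinyl groups, the catalyst loads on a C7 vinyl group and closes onto the C10 vinyl group to make C8=C9, and C7 is set because closure (and equilibration through ring-opening by the remaining vinyl group) favours the product whose remaining vinyl group is equatorial (β) and trans to the 6α-hydroxyl.

**Step 14**
Reactants: 21 ring B alcohol; 22 angelic acid
Product: 24 6α-angelate, via mixed anhydride 23 (not isolated)
Conditions: 22, 2,4,6-trichlorobenzoyl chloride, Et3N, toluene, rt; then 21, 80 °C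
Reagents that add atoms: none
Why: Yamaguchi-type mixed-anhydride esterification without DMAP is the established way to acylate hindered secondary alcohols with angelic acid without (Z)-to-(E) drift to the tiglate, and the C6–O bond is not broken, so its configuration is kept.

**Step 15**
Reactants: 24 6α-angelate
Product: 26 primary alcohol (C7–C11H2–C12H2OH), via B-alkyl-9-BBN adduct 25 (not isolated)
Conditions: 9-BBN, THF, 0 °C to rt; then NaBO3·4H2O, THF/H2O, rt
Reagents that add atoms: sodium perborate, O[B-]1(O)OO[B-](O)(O)OO1.[Na+].[Na+]
Why: In hydroboration–oxidation, 9-BBN reacts far faster with the monosubstituted vinyl group than with the hindered ring alkene or the conjugated angelate and places boron on the terminal carbon C12, and the perborate work-up is mild enough for the ester.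

**Step 16**
Reactants: 26 primary alcohol
Product: 27 C12 aldehyde
Conditions: Dess–Martin periodinane, NaHCO3, CH2Cl2, 0 °C to rt
Reagents that add atoms: none
Why: Dess–Martin oxidation stops at the aldehyde and tolerates the alkene, the ester and the ether bridge.

**Step 17**
Reactants: 27 C12 aldehyde
Product: 28 2-substituted acrolein (C11=C13H2; C12 CHO)
Conditions: 37% aq HCHO, pyrrolidine (10 mol %), propionic acid (10 mol %), iPrOH, 45 °C
Reagents that add atoms: formaldehyde, C=O
Why: Amine-catalysed α-methylenation of an aldehyde with formaldehyde (Mannich condensation–elimination through the enamine) installs C13 under nearly neutral conditions that should spare the angelate and the doubly allylic C7–H.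

**Step 18**
Reactants: 28 enal
Product: 29 2-substituted acrylic acid (C12 CO2H)
Conditions: NaClO2, NaH2PO4, 2-methylbut-2-ene, tBuOH/H2O, 0 °C to rt
Reagents that add atoms: sodium chlorite, [Na+].[O-]Cl=O
Why: Pinnick oxidation is selective for the aldehyde, with excess 2-methylbut-2-ene to intercept HOCl before it reaches C8=C9.

**Step 19**
Reactants: 29 acrylic acid
Product: 31 target CNP0328162.1, via epoxy acid 30 (not isolated)
Conditions: mCPBA, CH2Cl2, 0 °C to rt; then camphorsulfonic acid (10 mol %), rt
Reagents that add atoms: 3-chloroperoxybenzoic acid, OOC(=O)c1cccc(Cl)c1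
Why: Prilezhaev epoxidation picks the only electron-rich alkene (C8=C9) and should come from the α face, opposite the axial C14 methyl and the β side chain, and the C12 acid then opens the epoxide at C8 from the β face (5-exo-tet, trans-diaxial, Fürst–Plattner), which sets the 8β-O of the cis-fused lactone and leaves 9α-OH, attack at neopentyl C9 being hindered and out of reach.

**Compound list**
1 | (−)-menthol, (1R,2S,5R)-2-isopropyl-5-methylcyclohexan-1-ol | CC(C)[C@@H]1CC[C@@H](C)C[C@H]1O | starting material
2 | 2-bromopropanoyl bromide | CC(Br)C(=O)Br | starting material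
3 | (1R,2S,5R)-menthyl 2-bromopropanoate | CC(Br)C(=O)O[C@@H]1C[C@H](C)CC[C@H]1C(C)C | intermediate
4 | [1-(menthyloxy)-1-oxopropan-2-yl]triphenylphosphonium bromide | CC(C(=O)O[C@@H]1C[C@H](C)CC[C@H]1C(C)C)[P+](c1ccccc1)(c1ccccc1)c1ccccc1.[Br-] | intermediate
5 | menthyl 2-(triphenylphosphoranylidene)propanoate | CC(C(=O)O[C@@H]1C[C@H](C)CC[C@H]1C(C)C)=P(c1ccccc1)(c1ccccc1)c1ccccc1 | intermediate
6 | glyoxylic acid monohydrate | OC(O)C(=O)O | starting material
7 | (E)-4-(menthyloxy)-3-methyl-4-oxobut-2-enoic acid | O=C(O[C@@H]1C[C@H](C)CC[C@H]1C(C)C)/C(C)=C/C(=O)O | intermediate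
8 | furan-2-ylmethanethiol | SCc1ccco1 | starting material
9 | (E)-4-(menthyloxy)-3-methyl-4-oxobut-2-enoyl chloride | O=C(O[C@@H]1C[C@H](C)CC[C@H]1C(C)C)/C(C)=C/C(=O)Cl | intermediate
10 | S-furfuryl menthyl (E)-2-methylbut-2-enedioate thioester (key-step precursor) | O=C(O[C@@H]1C[C@H](C)CC[C@H]1C(C)C)/C(C)=C/C(=O)SCc1ccco1 | intermediate
11 | thiolactone-fused 7-oxabicyclo[2.2.1]hept-2-ene, C6 exo, C9 menthyl ester endo, C14 exo (key-step product) | O=C3[C@@H]1[C@@](C)(C(=O)O[C@@H]4C[C@H](C)CC[C@H]4C(C)C)[C@H]2C=C[C@]1(CS3)O2 | intermediate
12 | hydroxy ester: exo CH2OH (C6), endo menthyl ester (C9), C14 and C15 methyls | OC[C@@H]1[C@@](C)(C(=O)O[C@@H]3C[C@H](C)CC[C@H]3C(C)C)[C@H]2CC[C@]1(C)O2 | intermediate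
13 | C6 aldehyde, C9 menthyl ester | O=C[C@@H]1[C@@](C)(C(=O)O[C@@H]3C[C@H](C)CC[C@H]3C(C)C)[C@H]2CC[C@]1(C)O2 | intermediate
14 | penta-1,4-dien-3-ol | C=CC(O)C=C | starting material
15 | (E)-5-bromopenta-1,3-diene | C=C/C=C/CBr | intermediate
16 | (E)-penta-2,4-dienylindium dibromide (simplest form of the sesquibromide) | C=C/C=C/C[In](Br)Br | intermediate
17 | 6α-alcohol with C7 divinyl group, C9 menthyl ester | C=CC(C=C)[C@H](O)[C@@H]1[C@@](C)(C(=O)O[C@@H]3C[C@H](C)CC[C@H]3C(C)C)[C@H]2CC[C@]1(C)O2 | intermediate
18 | diol (6α-OH, C9 CH2OH) | C=CC(C=C)[C@H](O)[C@@H]1[C@@](C)(CO)[C@H]2CC[C@]1(C)O2 | intermediate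
19 | hydroxy aldehyde (6α-OH, C9 CHO) | C=CC(C=C)[C@H](O)[C@@H]1[C@@](C)(C=O)[C@H]2CC[C@]1(C)O2 | intermediate
20 | triene alcohol | C=CC(C=C)[C@H](O)[C@@H]1[C@@](C)(C=C)[C@H]2CC[C@]1(C)O2 | intermediate
21 | 1β,4β-epoxy-6α-hydroxy-7β-vinyl ring B cyclohexene (C8=C9) | C=C[C@H]3[C@H](O)[C@@H]1[C@@](C)(C=C3)[C@H]2CC[C@]1(C)O2 | intermediate
22 | angelic acid, (Z)-2-methylbut-2-enoic acid | C/C=C(/C)C(=O)O | starting material
23 | angelic 2,4,6-trichlorobenzoic anhydride | C/C=C(/C)C(=O)OC(=O)c1c(Cl)cc(Cl)cc1Cl | intermediate
24 | 6α-angelate of 21 | C=C[C@H]3[C@H](OC(=O)/C(C)=C\C)[C@@H]1[C@@](C)(C=C3)[C@H]2CC[C@]1(C)O2 | intermediate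
25 | B-(C12-alkyl)-9-borabicyclo[3.3.1]nonane | C1CC2CCCC(C1)B2CC[C@H]3[C@H](OC(=O)/C(C)=C\C)[C@@H]4[C@@](C)(C=C3)[C@H]5CC[C@]4(C)O5 | intermediate
26 | C12 primary alcohol | OCC[C@H]3[C@H](OC(=O)/C(C)=C\C)[C@@H]1[C@@](C)(C=C3)[C@H]2CC[C@]1(C)O2 | intermediate
27 | C12 aldehyde | O=CC[C@H]3[C@H](OC(=O)/C(C)=C\C)[C@@H]1[C@@](C)(C=C3)[C@H]2CC[C@]1(C)O2 | intermediate
28 | α-methylene aldehyde (C11=C13) | C=C(C=O)[C@H]3[C@H](OC(=O)/C(C)=C\C)[C@@H]1[C@@](C)(C=C3)[C@H]2CC[C@]1(C)O2 | intermediate
29 | α-methylene acid | C=C(C(=O)O)[C@H]3[C@H](OC(=O)/C(C)=C\C)[C@@H]1[C@@](C)(C=C3)[C@H]2CC[C@]1(C)O2 | intermediate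
30 | 8α,9α-epoxy acid | C=C(C(=O)O)[C@H]3[C@H](OC(=O)/C(C)=C\C)[C@@H]1[C@@](C)([C@@H]4O[C@H]34)[C@H]2CC[C@]1(C)O2 | intermediate
31 | 1β,4β-epoxy-6α-angeloyloxy-9α-hydroxyeudesm-11(13)-en-12,8β-olide (CNP0328162.1) | C=C1C(=O)O[C@H]2[C@@H]1[C@H](OC(=O)/C(C)=C\C)[C@@H]1[C@@](C)([C@@H]2O)[C@H]2CC[C@]1(C)O2 | target

**Count**
Total steps: 19. Longest linear sequence: 18 (steps 1–7 and 9–19). Step 8 is a one-step side branch.

**Steps most likely to fail**

*Step 5 (labelled).*
- What may go wrong: the equilibrium may stay on the side of the open thioester, the thioester may not reach the folded rotamer, or ionisation of the furfuryl C–S bond may start polymerisation.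
- Fallback: known chemistry with an oxygen tether and later deoxygenation. It sets out from acid chloride 9 and comes back at aldehyde 13. Compound 9 is esterified with furfuryl alcohol and pyridine to furfuryl menthyl mesaconate F1, a member of the 2-furfuryl fumarate class whose ester-tethered furan Diels–Alder closure is established. Warming in acetonitrile should give the lactone-fused oxanorbornene F2. This is hydrogenated at once (H2, Pd/C, EtOAc) to the saturated lactone F3 and freed from its facial diastereomer at that stage. MeNH(OMe)·HCl with AlMe3 opens the lactone to the hydroxy Weinreb amide F4. 1,1'-Thiocarbonyldiimidazole converts the C15 alcohol into the imidazolyl thionocarbonate F5. Bu3SnH and AIBN in hot toluene (Barton–McCombie deoxygenation) leave the C15 methyl group in Weinreb amide F6. DIBAL-H at −78 °C then reduces the amide, not the hindered menthyl ester, to 13.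

*Step 13.*
- What may go wrong: closure against the strain of a six-membered ring trans-fused to the oxanorbornane may be slow enough for intermolecular metathesis of the free vinyl groups to win. Discrimination between the two diastereotopic vinyl groups may be weak, and alkene migration in the skipped diene may intervene.
- Fallback: the ring is closed by an irreversible carbonyl olefination instead of olefin–olefin exchange. It sets out from hydroxy aldehyde 19, comes back at 21, and bypasses step 12. Compound 19 is silylated (TESOTf, 2,6-lutidine) to the triethylsilyl ether aldehyde F7. One equivalent of Mo(=CHCMe2Ph)(=N-2,6-iPr2C6H3)[OCMe(CF3)2]2 in benzene first exchanges with an unhindered C7 vinyl group. The new alkylidene then olefinates the hindered C9 aldehyde within the molecule (alkylidene-mediated olefin metathesis/carbonyl olefination), driven by the Mo=O bond, to give the silylated ring B cyclohexene F8. TBAF frees 21.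

*Step 9.*
- What may go wrong: facial selectivity at the C6 aldehyde may be poor, because C14 and C15 flank it almost evenly and chelation to the bridge oxygen may be weak.
- Fallback: catalyst control in place of substrate control. It sets out from aldehyde 13 and bromide 15 and comes back at 17. Bromide 15 is converted (Mg, then 2-isopropoxy-4,4,5,5-tetramethyl-1,3,2-dioxaborolane) into (E)-penta-2,4-dienyl pinacol boronate F9. This adds to 13 at its γ-carbon through a closed chair transition state under catalysis by the chiral phosphoric acid TRIP (3,3'-bis(2,4,6-triisopropylphenyl)-1,1'-binaphthyl-2,2'-diyl hydrogen phosphate). The (S)-enantiomer is expected, by analogy with simple aldehydes, to deliver the (6S) alcohol.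

**Further compounds**
F1 | step 5 | furan-2-ylmethyl menthyl (E)-2-methylbut-2-enedioate | O=C(O[C@@H]1C[C@H](C)CC[C@H]1C(C)C)/C(C)=C/C(=O)OCc1ccco1
F2 | step 5 | lactone-fused 7-oxabicyclo[2.2.1]hept-2-ene, C9 menthyl ester endo | O=C3[C@@H]1[C@@](C)(C(=O)O[C@@H]4C[C@H](C)CC[C@H]4C(C)C)[C@H]2C=C[C@]1(CO3)O2
F3 | step 5 | saturated lactone | O=C3[C@@H]1[C@@](C)(C(=O)O[C@@H]4C[C@H](C)CC[C@H]4C(C)C)[C@H]2CC[C@]1(CO3)O2
F4 | step 5 | C6 Weinreb amide with C15 CH2OH | CON(C)C(=O)[C@@H]1[C@@](C)(C(=O)O[C@@H]3C[C@H](C)CC[C@H]3C(C)C)[C@H]2CC[C@]1(CO)O2
F5 | step 5 | C15 O-(imidazol-1-ylthiocarbonyl) derivative of F4 | CON(C)C(=O)[C@@H]1[C@@](C)(C(=O)O[C@@H]3C[C@H](C)CC[C@H]3C(C)C)[C@H]2CC[C@]1(COC(=S)n3ccnc3)O2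
F6 | step 5 | C6 Weinreb amide with C15 methyl | CON(C)C(=O)[C@@H]1[C@@](C)(C(=O)O[C@@H]3C[C@H](C)CC[C@H]3C(C)C)[C@H]2CC[C@]1(C)O2
F7 | step 13 | 6α-triethylsilyl ether of 19 | C=CC(C=C)[C@H](O[Si](CC)(CC)CC)[C@@H]1[C@@](C)(C=O)[C@H]2CC[C@]1(C)O2
F8 | step 13 | 6α-triethylsilyl ether of 21 | C=C[C@H]3[C@H](O[Si](CC)(CC)CC)[C@@H]1[C@@](C)(C=C3)[C@H]2CC[C@]1(C)O2
F9 | step 9 | (E)-2-(penta-2,4-dienyl)-4,4,5,5-tetramethyl-1,3,2-dioxaborolane | C=C/C=C/CB1OC(C)(C)C(C)(C)O1
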